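**Retrosynthetic overview**

1. Numbering: ring A = C1(=O)–C2(Me)=C3(OMe)–C4Me2–C5(=O)–C6 (spiro); ring B = C6–C7–C8(chain)–C9–C10–C11(iPr). The target is (6R,11S), with isopropyl cis to the C1 carbonyl.
2. Target ⇒ C8-alkylated spiro enone: the C9 ketone is removed through its tosylhydrazone with shift of C7=C8 to C8=C9. The C8–chain bond comes from a Negishi coupling of the C8 iodide.
3. Key disconnection C11–isopropyl: the retron is the achiral spiro cyclohexa-2,5-dienone. Its ring B (carbonyl at C9) is bisected by a mirror plane that contains ring A, so C7/C11 and C8/C10 are enantiotopic, and C6 and C11 become stereogenic only when one arm is alkylated.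
4. Dienone ⇒ spiro cyclohexanone (dehydrogenation) ⇒ ring A dione + divinyl ketone (double Michael addition at C6). Ring A dione ⇒ methyl 2,6-dihydroxy-4-methoxybenzoate by dearomatising C-trimethylation (the arene symmetry places OMe between C-Me and CMe2), then loss of the ester.
5. Ring order: ring A first (from the arene), ring B second (spiroannulation); no ring is formed at or after the key step.

Key step: step 6

Assumption: the sense of induction of the phosphoramidite cannot be predicted with confidence for this substrate; the (S,R,R) ligand is written, and its mirror image is used if the first run shows the opposite sense.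
Remark: the C6 descriptor switches between R and S along the route only because the CIP priorities of C7 and C11 change; the spatial arrangement stays the same.

**Route**

Step 1
Reactants: 1 methyl 2,4,6-trihydroxybenzoate
Product: 2 methyl 2,6-dihydroxy-4-methoxybenzoate
Conditions: MeI (1.05 equiv), K2CO3 (1.0 equiv), acetone, rt
Reagents that add atoms: iodomethane, CI
Why: Williamson ether synthesis at the 4-OH, which is the most acidic hydroxyl and the only one not held in a hydrogen bond to the ester carbonyl, so one equivalent of weak base and MeI should give the para methyl ether.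

Step 2
Reactants: 2 methyl 2,6-dihydroxy-4-methoxybenzoate
Product: 3 methyl 2-hydroxy-4-methoxy-3,3,5-trimethyl-6-oxocyclohexa-1,4-diene-1-carboxylate (drawn as one enol tautomer)
Conditions: NaOMe (4 equiv), MeI (5 equiv), MeOH, 0 to 50 °C; then cold 1 M HCl to pH 3
Reagents that add atoms: iodomethane, CI
Why: Dearomatising nuclear C-methylation of a phloroglucinol-type phenoxide in a protic solvent: C3 and C5 are methylated first and the third methyl enters at either of these now equivalent carbons, so the mirror symmetry of the arene allows a single constitution with OMe between C-Me and CMe2, while the ester-bearing carbon is deactivated and stays free of methyl.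

Step 3
Reactants: 3 methyl 2-hydroxy-4-methoxy-3,3,5-trimethyl-6-oxocyclohexa-1,4-diene-1-carboxylate
Product: 4 5-methoxy-4,6,6-trimethylcyclohex-4-ene-1,3-dione
Conditions: DMSO–H2O (10:1), 120 °C, N2
Reagents that add atoms: none
Why: Hydrolytic decarbomethoxylation of an enolised 2-acyl β-keto ester under neutral conditions (the behaviour of alkoxycarbonyl tetramic acids and related cyclic tricarbonyl esters in hot wet solvents), chosen because neither acid nor hydroxide is present to hydrolyse the hindered vinylogous methyl ester; the β-keto acid loses CO2 as it forms.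

Step 4
Reactants: 4 5-methoxy-4,6,6-trimethylcyclohex-4-ene-1,3-dione; 5 1,5-dichloropentan-3-one
Product: 8 3-methoxy-2,4,4-trimethylspiro[5.5]undec-2-ene-1,5,9-trione, via penta-1,4-dien-3-one 6 (not isolated), via mono-Michael adduct 7 (not isolated)
Conditions: Et3N (3 equiv), MeCN, slow addition of 5, 0 °C to rt
Reagents that add atoms: none
Why: Double Michael addition ([5+1] spiroannulation): Et3N eliminates HCl twice from 5 to release divinyl ketone 6, the dione carbon C6 adds to one vinyl group to give 7, and the resulting 2-alkyl-1,3-dione enolate closes ring B by 6-endo-trig Michael addition, the O-alkylation alternative requiring an eight-membered ring.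

Step 5
Reactants: 8 3-methoxy-2,4,4-trimethylspiro[5.5]undec-2-ene-1,5,9-trione
Product: 10 3-methoxy-2,4,4-trimethylspiro[5.5]undeca-2,7,10-triene-1,5,9-trione, via racemic spiro mono-enone 9 (not isolated)
Conditions: IBX (3.5 equiv), 4-methoxypyridine N-oxide (3.5 equiv), DMSO, 25 to 45 °C
Reagents that add atoms: none
Why: IBX dehydrogenation of a 4,4-disubstituted cyclohexanone to the cyclohexa-2,5-dienone through enone 9; ring A has no enolisable hydrogen and the N-oxide additive lets the oxidation run near room temperature, which limits exposure of the acid- and nucleophile-sensitive 4,4-diacyl dienone.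

Step 6
Reactants: 10 3-methoxy-2,4,4-trimethylspiro[5.5]undeca-2,7,10-triene-1,5,9-trione; 11 diisopropylzinc
Product: 13 (6R,11S)-3-methoxy-2,4,4-trimethyl-11-(propan-2-yl)spiro[5.5]undeca-2,7-diene-1,5,9-trione, via isopropylzinc dienolate 12 (not isolated)
Conditions: Cu(OTf)2 (3 mol %), (S,R,R)-phosphoramidite [(S)-BINOL-derived, N,N-bis((R)-1-phenylethyl)] (6 mol %), Zn(iPr)2 (1.5 equiv), toluene, −30 °C; then sat. aq NH4Cl
Reagents that add atoms: none
Why: Transmetalation of Zn(iPr)2 to the copper–phosphoramidite complex gives an isopropylcopper species that binds one enone arm of 10 and transfers isopropyl to its β-carbon C11, leaving the isopropylzinc dienolate 12, which is inert to a second addition and is protonated at C10 on work-up. The closest known reaction type is the copper/phosphoramidite-catalysed dialkylzinc desymmetrisation of 4,4-disubstituted cyclohexa-2,5-dienones; no ring is closed. The ligand fixes the configuration of the new C11 centre (11S wanted), and because C7 and C11 are enantiotopic, this choice together with the face of ring B that is attacked also fixes C6. The step needs attack on the face of ring B that carries C1 (giving 6R, isopropyl cis to C1): the vinylogous-ester carbonyl at C1 is the more Lewis-basic oxygen and can hold the zinc reagent on its side, while the opposite face lies under the C5 carbonyl and the C4 gem-dimethyl group. Ring A has no enolisable hydrogen and no second acceptor (C3 is a fully substituted, donor-deactivated β-carbon), so the only competing processes are the diastereomeric addition and cleavage of a C6–acyl bond, which low temperature and the non-nucleophilic medium should hold back.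

Step 7
Reactants: 13 (6R,11S)-3-methoxy-2,4,4-trimethyl-11-(propan-2-yl)spiro[5.5]undeca-2,7-diene-1,5,9-trione
Product: 14 (6S,11S)-8-iodo-3-methoxy-2,4,4-trimethyl-11-(propan-2-yl)spiro[5.5]undeca-2,7-diene-1,5,9-trione
Conditions: I2 (2 equiv), pyridine–CH2Cl2 (1:1), 0 °C to rt
Reagents that add atoms: iodine, II
Why: Pyridine-mediated α-iodination of an enone (conjugate addition of pyridine at C7, iodination of the enolate at C8, elimination), a standard reaction of 4,4-disubstituted cyclohex-2-enones; the fully substituted ring A alkene has no hydrogen to lose and C10 is not enolised by pyridine.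

Step 8
Reactants: 15 5-bromo-2-methylpent-2-ene
Product: 16 (4-methylpent-3-en-1-yl)zinc bromide (THF solution, titrated and used directly)
Conditions: Zn dust (activated with 1,2-dibromoethane and TMSCl), LiCl, THF, 50 °C
Reagents that add atoms: zinc, [Zn]
Why: Direct oxidative insertion of activated Zn into a primary alkyl bromide, accelerated by LiCl, which leaves the trisubstituted alkene untouched and gives a reagent that tolerates ketones.

Step 9
Reactants: 14 (6S,11S)-8-iodo-3-methoxy-2,4,4-trimethyl-11-(propan-2-yl)spiro[5.5]undeca-2,7-diene-1,5,9-trione; 16 (4-methylpent-3-en-1-yl)zinc bromide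
Product: 17 (6S,11S)-3-methoxy-2,4,4-trimethyl-8-(4-methylpent-3-en-1-yl)-11-(propan-2-yl)spiro[5.5]undeca-2,7-diene-1,5,9-trione
Conditions: PdCl2(dppf) (5 mol %), 16 (1.5 equiv), THF, 25 to 45 °C
Reagents that add atoms: none
Why: Negishi sp2–sp3 coupling of an α-iodoenone with a primary alkylzinc halide, in which the dppf ligand speeds reductive elimination relative to β-hydride elimination and the organozinc does not add to any of the three carbonyl groups.

Step 10
Reactants: 17 (6S,11S)-3-methoxy-2,4,4-trimethyl-8-(4-methylpent-3-en-1-yl)-11-(propan-2-yl)spiro[5.5]undeca-2,7-diene-1,5,9-trione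
Product: 18 N'-[(6S,11S)-3-methoxy-2,4,4-trimethyl-8-(4-methylpent-3-en-1-yl)-1,5-dioxo-11-(propan-2-yl)spiro[5.5]undeca-2,7-dien-9-ylidene]-4-methylbenzenesulfonohydrazide (C=N isomers as formed)
Conditions: TsNHNH2 (1.2 equiv), PPTS (5 mol %), MeOH, 40 °C
Reagents that add atoms: 4-methylbenzenesulfonohydrazide, Cc1ccc(cc1)S(=O)(=O)NN
Why: Hydrazone formation at the only accessible ketone, C9, since C1 is a deactivated vinylogous-ester carbonyl and C5 lies between two quaternary carbons; MeOH as solvent makes any acid-catalysed exchange at the C3 methoxy group degenerate.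

Step 11
Reactants: 18 the C9 tosylhydrazone
Product: 21 (6R,11S)-3-methoxy-2,4,4-trimethyl-8-(4-methylpent-3-en-1-yl)-11-(propan-2-yl)spiro[5.5]undeca-2,8-diene-1,5-dione, via N-boryl tosylhydrazine 19 (not isolated), via allylic diazene 20 (not isolated)
Conditions: catecholborane (2.5 equiv), CHCl3, 0 °C; then NaOAc·3H2O, 60 °C
Reagents that add atoms: none
Why: Reduction of an α,β-unsaturated tosylhydrazone with catecholborane: hydride adds to C9, acetate then expels sulfinate from 19 to give allylic diazene 20, and its retro-ene loss of N2 places hydrogen on C7 and the alkene at C8=C9, while C6 and C11 are not involved and keep their configuration.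

**Compound list**

1 | methyl 2,4,6-trihydroxybenzoate | COC(=O)c1c(O)cc(O)cc1O | starting material
2 | methyl 2,6-dihydroxy-4-methoxybenzoate | COC(=O)c1c(O)cc(OC)cc1O | intermediate
3 | methyl 2-hydroxy-4-methoxy-3,3,5-trimethyl-6-oxocyclohexa-1,4-diene-1-carboxylate | COC(=O)C1=C(O)C(C)(C)C(OC)=C(C)C1=O | intermediate
4 | 5-methoxy-4,6,6-trimethylcyclohex-4-ene-1,3-dione | COC1=C(C)C(=O)CC(=O)C1(C)C | intermediate
5 | 1,5-dichloropentan-3-one | ClCCC(=O)CCCl | starting material
6 | penta-1,4-dien-3-one (divinyl ketone) | C=CC(=O)C=C | intermediate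
7 | 5-methoxy-4,6,6-trimethyl-2-(3-oxopent-4-en-1-yl)cyclohex-4-ene-1,3-dione (mono-Michael adduct) | COC1=C(C)C(=O)C(CCC(=O)C=C)C(=O)C1(C)C | intermediate
8 | 3-methoxy-2,4,4-trimethylspiro[5.5]undec-2-ene-1,5,9-trione | COC1=C(C)C(=O)C2(CCC(=O)CC2)C(=O)C1(C)C | intermediate
9 | rac-3-methoxy-2,4,4-trimethylspiro[5.5]undeca-2,7-diene-1,5,9-trione (spiro mono-enone) | COC1=C(C)C(=O)C2(C=CC(=O)CC2)C(=O)C1(C)C | intermediate
10 | 3-methoxy-2,4,4-trimethylspiro[5.5]undeca-2,7,10-triene-1,5,9-trione | COC1=C(C)C(=O)C2(C=CC(=O)C=C2)C(=O)C1(C)C | intermediate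
11 | diisopropylzinc | CC(C)[Zn]C(C)C | starting material
12 | isopropylzinc dienolate of 13 (O-zinc at C9, C7=C8 and C9=C10) | COC1=C(C)C(=O)[C@]2(C=CC(O[Zn]C(C)C)=C[C@H]2C(C)C)C(=O)C1(C)C | intermediate
13 | (6R,11S)-3-methoxy-2,4,4-trimethyl-11-(propan-2-yl)spiro[5.5]undeca-2,7-diene-1,5,9-trione | COC1=C(C)C(=O)[C@]2(C=CC(=O)C[C@H]2C(C)C)C(=O)C1(C)C | intermediate
14 | (6S,11S)-8-iodo-3-methoxy-2,4,4-trimethyl-11-(propan-2-yl)spiro[5.5]undeca-2,7-diene-1,5,9-trione | COC1=C(C)C(=O)[C@]2(C=C(I)C(=O)C[C@H]2C(C)C)C(=O)C1(C)C | intermediate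
15 | 5-bromo-2-methylpent-2-ene | CC(C)=CCCBr | starting material
16 | (4-methylpent-3-en-1-yl)zinc bromide | CC(C)=CCC[Zn]Br | intermediate
17 | (6S,11S)-3-methoxy-2,4,4-trimethyl-8-(4-methylpent-3-en-1-yl)-11-(propan-2-yl)spiro[5.5]undeca-2,7-diene-1,5,9-trione | COC1=C(C)C(=O)[C@]2(C=C(CCC=C(C)C)C(=O)C[C@H]2C(C)C)C(=O)C1(C)C | intermediate
18 | N'-[(6S,11S)-3-methoxy-2,4,4-trimethyl-8-(4-methylpent-3-en-1-yl)-1,5-dioxo-11-(propan-2-yl)spiro[5.5]undeca-2,7-dien-9-ylidene]-4-methylbenzenesulfonohydrazide | COC1=C(C)C(=O)[C@]2(C=C(CCC=C(C)C)C(=NNS(=O)(=O)c3ccc(C)cc3)C[C@H]2C(C)C)C(=O)C1(C)C | intermediate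
19 | N-(1,3,2-benzodioxaborol-2-yl) tosylhydrazine at C9 of the (6S,11S) skeleton (C9 configuration not controlled) | COC1=C(C)C(=O)[C@]2(C=C(CCC=C(C)C)C(N(NS(=O)(=O)c3ccc(C)cc3)B3Oc4ccccc4O3)C[C@H]2C(C)C)C(=O)C1(C)C | intermediate
20 | allylic diazene at C9 of the (6S,11S) skeleton (C9 configuration not controlled) | COC1=C(C)C(=O)[C@]2(C=C(CCC=C(C)C)C(N=N)C[C@H]2C(C)C)C(=O)C1(C)C | intermediate
21 | (6R,11S)-3-methoxy-2,4,4-trimethyl-8-(4-methylpent-3-en-1-yl)-11-(propan-2-yl)spiro[5.5]undeca-2,8-diene-1,5-dione | COC1=C(C)C(=O)[C@]2(CC(CCC=C(C)C)=CC[C@H]2C(C)C)C(=O)C1(C)C | target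

**Step count and risks**

Total steps: 11. Longest linear sequence: 10 (steps 1–7 and 9–11 from methyl 2,4,6-trihydroxybenzoate; step 8 is a one-step branch).

Steps most likely to fail:

Step 6 (key step). What may go wrong: too little discrimination between the two faces of ring B, so that the ligand sets the 11S centre on both arms and the C6 epimer forms alongside; slow transfer of a secondary alkyl group to a carbon next to the quaternary spiro centre; or cleavage of a C6–acyl bond with aromatisation of ring B under electron-transfer conditions. Fallback, setting out from 10: a Hayashi–Miyaura addition replaces the copper–zinc system. Potassium isopropenyltrifluoroborate with [RhCl(C2H4)2]2 and (S)-BINAP (enantiomer chosen as for step 6), Et3N, toluene–H2O, 60 °C, should give (6R,11S)-3-methoxy-2,4,4-trimethyl-11-(prop-1-en-2-yl)spiro[5.5]undeca-2,7-diene-1,5,9-trione F1 by sterically governed carbometalation away from the C4 gem-dimethyl/C5 side. Iodination under the conditions of step 7 should give (6S,11S)-8-iodo-3-methoxy-2,4,4-trimethyl-11-(prop-1-en-2-yl)spiro[5.5]undeca-2,7-diene-1,5,9-trione F2. Coupling with 16 under the conditions of step 9 should give (6R,11S)-3-methoxy-2,4,4-trimethyl-8-(4-methylpent-3-en-1-yl)-11-(prop-1-en-2-yl)spiro[5.5]undeca-2,7-diene-1,5,9-trione F3. Hydrogenation with H2 and RhCl(PPh3)3 in toluene, which reduces a 1,1-disubstituted alkene in preference to trisubstituted and conjugated ones (the carvone case), returns to the route at 17.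

Step 5. What may go wrong: acid-promoted acyl migration from C6 (dienone–phenol rearrangement) or nucleophilic C6–acyl cleavage of the 4,4-diacyl dienone during the oxidation, or a stalled second dehydrogenation. Fallback, setting out from 8: two Saegusa–Ito cycles under neutral conditions. TMSOTf and Et3N in CH2Cl2 at 0 °C should give 3-methoxy-2,4,4-trimethyl-9-[(trimethylsilyl)oxy]spiro[5.5]undeca-2,8-diene-1,5-dione F4, and Pd(OAc)2 in MeCN at rt converts it into 9, which is isolated this time. A second silylation should give the cross-conjugated 3-methoxy-2,4,4-trimethyl-9-[(trimethylsilyl)oxy]spiro[5.5]undeca-2,7,9-triene-1,5-dione F5 (C6 is quaternary, so only C10 can be deprotonated), and Pd(OAc)2 in MeCN returns to the route at 10.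

Step 3. What may go wrong: hydrolysis of the vinylogous methyl ester together with the ester in hot water, which would erase the position of the O-methyl group, or sluggish ester cleavage. Fallback, setting out from 3: thermal transesterification with benzyl alcohol in refluxing toluene with removal of MeOH (acylketene pathway of enolised β-keto esters) should give benzyl 2-hydroxy-4-methoxy-3,3,5-trimethyl-6-oxocyclohexa-1,4-diene-1-carboxylate F6. Hydrogenolysis (H2, Pd/C, EtOAc, rt) releases 2-hydroxy-4-methoxy-3,3,5-trimethyl-6-oxocyclohexa-1,4-diene-1-carboxylic acid F7, which decarboxylates without water or acid and returns to the route at 4.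

**Further compounds**

F1 | step 6 | (6R,11S)-3-methoxy-2,4,4-trimethyl-11-(prop-1-en-2-yl)spiro[5.5]undeca-2,7-diene-1,5,9-trione | COC1=C(C)C(=O)[C@]2(C=CC(=O)C[C@H]2C(C)=C)C(=O)C1(C)C
F2 | step 6 | (6S,11S)-8-iodo-3-methoxy-2,4,4-trimethyl-11-(prop-1-en-2-yl)spiro[5.5]undeca-2,7-diene-1,5,9-trione | COC1=C(C)C(=O)[C@]2(C=C(I)C(=O)C[C@H]2C(C)=C)C(=O)C1(C)C
F3 | step 6 | (6R,11S)-3-methoxy-2,4,4-trimethyl-8-(4-methylpent-3-en-1-yl)-11-(prop-1-en-2-yl)spiro[5.5]undeca-2,7-diene-1,5,9-trione | COC1=C(C)C(=O)[C@]2(C=C(CCC=C(C)C)C(=O)C[C@H]2C(C)=C)C(=O)C1(C)C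
F4 | step 5 | 3-methoxy-2,4,4-trimethyl-9-[(trimethylsilyl)oxy]spiro[5.5]undeca-2,8-diene-1,5-dione | COC1=C(C)C(=O)C2(CCC(O[Si](C)(C)C)=CC2)C(=O)C1(C)C
F5 | step 5 | 3-methoxy-2,4,4-trimethyl-9-[(trimethylsilyl)oxy]spiro[5.5]undeca-2,7,9-triene-1,5-dione | COC1=C(C)C(=O)C2(C=CC(O[Si](C)(C)C)=CC2)C(=O)C1(C)C
F6 | step 3 | benzyl 2-hydroxy-4-methoxy-3,3,5-trimethyl-6-oxocyclohexa-1,4-diene-1-carboxylate | O=C(OCc1ccccc1)C1=C(O)C(C)(C)C(OC)=C(C)C1=O
F7 | step 3 | 2-hydroxy-4-methoxy-3,3,5-trimethyl-6-oxocyclohexa-1,4-diene-1-carboxylic acid | OC(=O)C1=C(O)C(C)(C)C(OC)=C(C)C1=O
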